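The numbers in the tables are calculated on assumed constants; noise was put on by code.

Charging more coupling partner than starting material does not promise full conversion: the beta run held 1.80 equivalents, and its product stood at 74% at 15.0 d.

| flask | starting material | coupling partner | remark | time |
|---|---|---|---|---|
| eta | 0.050 M | 0.040 M (in portions, 3) | run made earlier; portions every 25 h |  |
| beta | 0.050 M | 0.090 M (in portions, 3) | run made earlier; portions every 25 h |  |
| zeta | 0.025 M | 0.060 M (in portions, 3) | run made earlier; portions every 25 h |  |
| flask | 0.050 M | 0.0600 M (in portions, 3) | the portions of coupling partner follow each other after 25 h, the first at the start | 15 d |

- eta (time / d: product / %): 2.50: 25; 5.00: 33; 8.00: 34; 10.0: 31; 12.0: 34; 15.0: 33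
- beta (time / d: product / %): 2.50: 57; 5.00: 67; 8.00: 68; 10.0: 73; 12.0: 74; 15.0: 74
- zeta (time / d: product / %): 1.25: 18; 2.50: 45; 4.00: 58; 8.00: 63; 15.0: 61

(scatter of a reading: 2 percentage points)

- the analysis behind the earlier runs scatters by 2 percentage points, standard deviation
- reactions considered so far: starting material + coupling partner -> product; coupling partner -> decomposed reagent
- the reaction counts as stopped when no species that holds the starting material changes by six tenths of a point or more over the second half of the time

1. at 15 d, what has stopped the reaction, if anything has (the coupling partner has run out first / all of the starting material has reacted / it is still moving)
2. how much product there is at 15 d, in percent of the starting material charged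

Coupling partner has a second fate: it decays to decomposed reagent, and what decays makes no product. The readings of eta, beta and zeta have levelled off by their last points, so each charge has split into product and loss, and the last reading shows the split. Coupling needs starting material and decay does not, so the partner lost per product should grow as the starting material shrinks. Multiplying that loss per product by the starting-material charge gives 0.0712 M for eta, 0.0716 M for beta and 0.0734 M for zeta, which started from half as much. Their mean, 0.0721 M, is the loss constant: partner lost per product made, times the starting-material charge. It puts the charge in place of the falling level of starting material, yet eta and beta, ending at 33% and 74%, give nearly the same value, so that error stays small here.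

Product is then the partner charge divided by one plus the loss constant over the starting-material charge. For the flask this reckoning gives 49.2%. The forecast stands slightly higher, at 51%, with the coupling partner has run out first: “the partner is gone and starting material remains”.

The simulation gives 50.2%, with the coupling partner has run out first.

    starting material + coupling partner → product, rate k1*[starting material]*[coupling partner]^1.5 (k = 3.60 L¹·⁵ mol⁻¹·⁵ h⁻¹)
    coupling partner → decomposed reagent (k = 0.0210 h⁻¹)

In the flask the coupling partner, charged at 1.20 equivalents, is the first to run out, down to 0.024% of its charge at 15.0 d, and the result reads back as a loss constant of 0.0695 M. Decay is the main reason for the shortfall: the same flask without it reaches 95.7% instead of 50.2%. With 0.12 M of starting material and the same partner charge, the loss constant 0.0721 M reckons 31.2%, and that neighbour flask holds 31.9%.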